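**Plan**

Atom numbers are eremophilane numbers: ring A = C1–C5 and C10, ring B = C5–C10, C14 on C5, C15 on C4, isopropenyl C11–C13 on C7.
- Retrosynthesis: cut the two ester C–O bonds, then C9–O and C7–C11 (enolate chemistry at the C8 ketone), then C3–O/C4–H (hydroboration of a C3=C4 alkene), then C1–C2 and C3=C4 together, leaving a ring-B cyclohexane.
- Forward: ring B by an enantioselective Diels–Alder reaction; ring A in one operation, in which a C1 radical adds to vinyltriphenylphosphonium (C2=C3) and the resulting C3 ylide closes on the C4 ketone; then decoration of rings A and B.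
- Enabling feature: C1 is a bare CH2 on C10, and C4 carries only the C15 methyl next to quaternary C5. A carboxymethyl arm on C10 (the carboxyl is a traceless radical precursor) and an acetyl group on C5, trans on ring B, are therefore all the annulation needs; CO2 and Ph3PO leave in the step.
- Stereochemistry: C5 from the chiral Diels–Alder catalyst; C10 from conjugate addition anti to a temporarily enlarged C5 side chain; C3 and C4 from hydroboration anti to the axial C5 methyl; C7 and C9 equatorial next to the C8 ketone.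

Key step: step 6

Assumption: the antipode of the chromium–salen catalyst that gives the (1S) quaternary centre of 3 is used (the other antipode would give the mirror-image series), and (2E)-3-methylpent-2-enoic acid 25 is taken as purchasable.

**Route**

Step 1
Reactants: 1 (E)-3-[(tert-butyldimethylsilyl)oxy]-N,N-dimethylbuta-1,3-dien-1-amine; 2 methacrolein
Product: 3 (1S,2R)-2-(dimethylamino)-4-[(tert-butyldimethylsilyl)oxy]-1-methylcyclohex-3-ene-1-carbaldehyde
Conditions: [Cr(L)]SbF6 (5 mol%; L = N,N′-bis(3,5-di-tert-butylsalicylidene)cyclohexane-1,2-diaminate(2−), one antipode; trivalent chromium), 4 Å molecular sieves, CH2Cl2, −40 °C; used crude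
Reagents that add atoms: none
Why: Catalytic enantioselective Diels–Alder reaction of a 1-amino-3-siloxy diene with an α-substituted acrolein, in which the amino terminus bonds to the α-carbon of methacrolein and the chiral Lewis acid fixes the dienophile face and hence the quaternary carbon (future C5); the amino-bearing centre is lost in step 2.

Step 2
Reactants: 3
Product: 5 (4S)-4-(1-hydroxyethyl)-4-methylcyclohex-2-en-1-one (both carbinol epimers), via carbinol cycloadduct 4 (not isolated)
Conditions: MeMgBr, THF, −78 °C; then 1 M HCl, THF, 0 °C to rt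
Reagents that add atoms: methylmagnesium bromide, C[Mg]Br
Why: Grignard addition to the non-enolisable aldehyde (the ketone is still masked as its silyl enol ether), then acid hydrolysis and β-elimination of dimethylamine to unmask the cyclohexenone; the new carbinol centre is uncontrolled and is erased by oxidation in step 5.

Step 3
Reactants: 5; 6 tert-butyl[(1-methoxyethenyl)oxy]dimethylsilane
Product: 9 methyl 2-[(1R,2S)-2-(1-hydroxyethyl)-2-methyl-5-oxocyclohexyl]acetate, via silyl ether 7 (not isolated), via silyl enol ether 8 (not isolated)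
Conditions: TBSOTf (1.15 equiv), 2,6-lutidine (1.05 equiv), CH2Cl2, −78 °C; then 6 (1.5 equiv), −78 to −30 °C; then aq. HF, MeCN, 0 °C to rt
Reagents that add atoms: none
Why: In situ silylation makes the C5 side chain much larger than the C5 methyl, so the silyl-triflate-catalysed Mukaiyama–Michael addition should occur on the enone face anti to it and set C10 with the acetate arm trans to the future C4 (1,2-induction, also the thermodynamically preferred arrangement); HF then removes both silyl groups.

Step 4
Reactants: 9; 10 ethylene glycol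
Product: 11 (4a′R,8a′S)-1′,8a′-dimethylhexahydrospiro[1,3-dioxolane-2,6′-isochromen]-3′(4′H)-one (trans-fused δ-lactone ketal, both C1′ epimers)
Conditions: PPTS (10 mol%), benzene, reflux, Dean–Stark trap
Reagents that add atoms: none
Why: Acid-catalysed ketalisation of the only ketone with azeotropic water removal, during which the δ-hydroxy ester should close to the trans-fused δ-lactone (a temporary ring); any ester left open converges in step 5.

Step 5
Reactants: 11
Product: 13 2-[(7R,8S)-8-acetyl-8-methyl-1,4-dioxaspiro[4.5]decan-7-yl]acetic acid, via lithium hydroxy carboxylate 12 (not isolated)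
Conditions: LiOH, THF/H2O, rt; then AZADO (2-azaadamantane N-oxyl, 5 mol%), NaOCl, KBr (cat.), NaHCO3, CH2Cl2/H2O, 0 °C; then 1 M HCl to pH 4, 0 °C
Reagents that add atoms: lithium hydroxide, [Li+].[OH-]
Why: Saponification opens the lactone to a hydroxy carboxylate that cannot relactonise, and nitroxyl-catalysed hypochlorite oxidation of the hindered secondary alcohol then gives the methyl ketone and removes the uncontrolled carbinol centre.

Step 6
Reactants: 13; 14 vinyltriphenylphosphonium bromide
Product: 16 (4a′S,8a′S)-4a′,5′-dimethyl-3′,4′,4a′,7′,8′,8a′-hexahydro-1′H-spiro[1,3-dioxolane-2,2′-naphthalene], via phosphorus ylide 15 (not isolated)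
Conditions: 14 (2 equiv), 4CzIPN (2,4,5,6-tetra(carbazol-9-yl)isophthalonitrile, 2 mol%), Cs2CO3 (1.5 equiv), DMSO, blue LEDs (450 nm), rt; then 40 °C
Reagents that add atoms: none
Why: Proposed new method: the caesium carboxylate of 13 is oxidised by photoexcited 4CzIPN and loses CO2 to give the primary C1 radical, which adds to the CH2 terminus (C2) of vinyltriphenylphosphonium; the α-phosphonio radical at C3 is reduced by the photocatalyst radical anion to ylide 15, which closes ring A by intramolecular Wittig olefination of the C4 ketone. The closest known reaction types are the photoredox three-component olefination of carboxylic acids, vinylphosphonium salts and carbonyl compounds and the classical conjugate-addition/intramolecular-Wittig annulation with vinylphosphonium salts; new here is their use as a ring closure onto a ketone. Ring A closes in a six-membered mode (6-exo-trig at the carbonyl) through the oxaphosphetane, giving the C3=C4 double bond with C15 in place. No stereocentre is created: the trans relationship of the C10 arm and the C5 acetyl group in 13 becomes the trans ring fusion. The step needs the nucleophilic C1 radical to add intermolecularly faster than it abstracts hydrogen (1,5-shift from the acetyl methyl) or is reduced, which the cationic, polarity-matched acceptor in excess should secure, and it needs the ylide to meet only one carbonyl group, which the ketal at C8 and the loss of the carboxyl group guarantee.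

Step 7
Reactants: 16
Product: 17 (4a′S,5′R,6′R,8a′S)-4a′,5′-dimethyloctahydro-1′H-spiro[1,3-dioxolane-2,2′-naphthalen]-6′-ol
Conditions: BH3·THF, THF, 0 °C to rt; then NaOH, H2O2, 0 °C to rt
Reagents that add atoms: hydrogen peroxide, OO
Why: Hydroboration–oxidation (syn, anti-Markovnikov): borane should add to the C3=C4 face opposite the axial C5 methyl, putting boron on C3 and hydrogen on C4 from the same face, so that the C3 hydroxyl is equatorial and trans to the C4 methyl, which ends cis to the C5 methyl; oxidation retains configuration.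

Step 8
Reactants: 17; 18 angelic acid ((2Z)-2-methylbut-2-enoic acid)
Product: 19 (4a′S,5′R,6′R,8a′S)-4a′,5′-dimethyloctahydro-1′H-spiro[1,3-dioxolane-2,2′-naphthalen]-6′-yl (2Z)-2-methylbut-2-enoate
Conditions: 18, 2,4,6-trichlorobenzoyl chloride, Et3N, toluene, rt; then 17, 75 °C
Reagents that add atoms: none
Why: Yamaguchi-type mixed-anhydride esterification, the established way to acylate hindered secondary alcohols with angelic acid without Z-to-E isomerisation to the tiglate.

Step 9
Reactants: 19
Product: 20 (4aS,5R,6R,8aS)-4a,5-dimethyl-2-oxodecahydronaphthalen-6-yl (2Z)-2-methylbut-2-enoate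
Conditions: PPTS (20 mol%), acetone/H2O (10:1), 55 °C
Reagents that add atoms: water, O
Why: Mild acid-catalysed hydrolysis of the dioxolane releases the C8 ketone and leaves the ester and the ring stereocentres untouched.

Step 10
Reactants: 20; 21 acetone
Product: 22 (3S,4aS,5R,6R,8aS)-3-(2-hydroxypropan-2-yl)-4a,5-dimethyl-2-oxodecahydronaphthalen-6-yl (2Z)-2-methylbut-2-enoate
Conditions: LiN(iPr)2 (1.05 equiv), THF, −78 °C; then acetone, −78 °C; aq. NH4Cl
Reagents that add atoms: none
Why: Aldol addition of the lithium enolate: kinetic enolisation of the trans-fused decalone is expected on the C7 side, away from the ring-fusion CH (as 3-keto-5α-steroids enolise towards C2), the ketone α-CH2 being far more acidic than any ester C–H; the C7 substituent takes the equatorial position (epimerisable centre).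

Step 11
Reactants: 22
Product: 23 (3S,4aS,5R,6R,8aS)-4a,5-dimethyl-2-oxo-3-(prop-1-en-2-yl)decahydronaphthalen-6-yl (2Z)-2-methylbut-2-enoate
Conditions: SOCl2, pyridine, CH2Cl2, −30 to 0 °C
Reagents that add atoms: none
Why: Dehydration of the tertiary alcohol through its chlorosulfite under basic, non-equilibrating conditions (E2 with loss of a methyl hydrogen) should favour the isopropenyl (β,γ-unsaturated) isomer over the conjugated isopropylidene ketone; C7 stays equatorial.

Step 12
Reactants: 23
Product: 24 (1S,3S,4aR,5R,6R,8aR)-1-hydroxy-4a,5-dimethyl-2-oxo-3-(prop-1-en-2-yl)decahydronaphthalen-6-yl (2Z)-2-methylbut-2-enoate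
Conditions: LiN(iPr)2 (1.1 equiv), THF, −78 °C; then 3-phenyl-2-(phenylsulfonyl)oxaziridine, −78 °C; aq. NH4Cl
Reagents that add atoms: 3-phenyl-2-(phenylsulfonyl)oxaziridine, O=S(=O)(c1ccccc1)N1OC1c1ccccc1
Why: Enolate α-hydroxylation: kinetic deprotonation at the less substituted C9 methylene, then oxygen transfer from the N-sulfonyloxaziridine on the face anti to the syn-axial C5 methyl, should give the equatorial C9 alcohol, which is also the thermodynamically preferred epimer next to the C8 ketone.

Step 13
Reactants: 24; 25 (2E)-3-methylpent-2-enoic acid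
Product: 26 (1S,3S,4aR,5R,6R,8aR)-4a,5-dimethyl-1-{[(2E)-3-methylpent-2-enoyl]oxy}-2-oxo-3-(prop-1-en-2-yl)decahydronaphthalen-6-yl (2Z)-2-methylbut-2-enoate (CNP0301161.1)
Conditions: DCC, DMAP (10 mol%), CH2Cl2, 0 °C to rt
Reagents that add atoms: none
Why: Steglich esterification of the secondary α-ketol with the E-configured acid under mild, nearly neutral conditions, which should leave the β,γ-unsaturated ketone and both ester double-bond geometries intact.

**Compound list**

1 | (E)-3-[(tert-butyldimethylsilyl)oxy]-N,N-dimethylbuta-1,3-dien-1-amine | CN(C)/C=C/C(=C)O[Si](C)(C)C(C)(C)C | starting material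
2 | methacrolein | C=C(C)C=O | starting material
3 | (1S,2R)-2-(dimethylamino)-4-[(tert-butyldimethylsilyl)oxy]-1-methylcyclohex-3-ene-1-carbaldehyde | C[C@]1(C=O)CCC(O[Si](C)(C)C(C)(C)C)=C[C@H]1N(C)C | intermediate
4 | 1-[(1S,2R)-2-(dimethylamino)-4-[(tert-butyldimethylsilyl)oxy]-1-methylcyclohex-3-en-1-yl]ethan-1-ol (both carbinol epimers) | CC(O)[C@@]1(C)CCC(O[Si](C)(C)C(C)(C)C)=C[C@H]1N(C)C | intermediate
5 | (4S)-4-(1-hydroxyethyl)-4-methylcyclohex-2-en-1-one (both carbinol epimers) | O=C1CC[C@](C)(C(C)O)C=C1 | intermediate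
6 | tert-butyl[(1-methoxyethenyl)oxy]dimethylsilane | C=C(OC)O[Si](C)(C)C(C)(C)C | starting material
7 | (4S)-4-{1-[(tert-butyldimethylsilyl)oxy]ethyl}-4-methylcyclohex-2-en-1-one (both epimers) | O=C1CC[C@](C)(C(C)O[Si](C)(C)C(C)(C)C)C=C1 | intermediate
8 | methyl 2-[(1S,6S)-3-[(tert-butyldimethylsilyl)oxy]-6-{1-[(tert-butyldimethylsilyl)oxy]ethyl}-6-methylcyclohex-2-en-1-yl]acetate (both epimers) | COC(=O)C[C@H]1C=C(O[Si](C)(C)C(C)(C)C)CC[C@]1(C)C(C)O[Si](C)(C)C(C)(C)C | intermediate
9 | methyl 2-[(1R,2S)-2-(1-hydroxyethyl)-2-methyl-5-oxocyclohexyl]acetate (both carbinol epimers) | COC(=O)C[C@H]1CC(=O)CC[C@]1(C)C(C)O | intermediate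
10 | ethylene glycol | OCCO | starting material
11 | (4a′R,8a′S)-1′,8a′-dimethylhexahydrospiro[1,3-dioxolane-2,6′-isochromen]-3′(4′H)-one (both C1′ epimers) | O=C1C[C@H]2CC3(CC[C@]2(C)C(C)O1)OCCO3 | intermediate
12 | lithium 2-[(7R,8S)-8-(1-hydroxyethyl)-8-methyl-1,4-dioxaspiro[4.5]decan-7-yl]acetate (both carbinol epimers) | [Li+].[O-]C(=O)C[C@H]1CC2(CC[C@]1(C)C(C)O)OCCO2 | intermediate
13 | 2-[(7R,8S)-8-acetyl-8-methyl-1,4-dioxaspiro[4.5]decan-7-yl]acetic acid | OC(=O)C[C@H]1CC2(CC[C@]1(C)C(C)=O)OCCO2 | intermediate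
14 | vinyltriphenylphosphonium bromide | C=C[P+](c1ccccc1)(c1ccccc1)c1ccccc1.[Br-] | starting material
15 | 1-[(7S,8S)-8-methyl-7-[3-(triphenyl-λ5-phosphanylidene)propyl]-1,4-dioxaspiro[4.5]decan-8-yl]ethan-1-one | C(=P(c1ccccc1)(c1ccccc1)c1ccccc1)CC[C@H]1CC2(CC[C@]1(C)C(C)=O)OCCO2 | intermediate
16 | (4a′S,8a′S)-4a′,5′-dimethyl-3′,4′,4a′,7′,8′,8a′-hexahydro-1′H-spiro[1,3-dioxolane-2,2′-naphthalene] | C13(OCCO1)CC[C@]2(C)C(C)=CCC[C@H]2C3 | intermediate
17 | (4a′S,5′R,6′R,8a′S)-4a′,5′-dimethyloctahydro-1′H-spiro[1,3-dioxolane-2,2′-naphthalen]-6′-ol | C13(OCCO1)CC[C@]2(C)[C@@H](C)[C@H](O)CC[C@H]2C3 | intermediate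
18 | angelic acid ((2Z)-2-methylbut-2-enoic acid) | C/C=C(/C)C(=O)O | starting material
19 | (4a′S,5′R,6′R,8a′S)-4a′,5′-dimethyloctahydro-1′H-spiro[1,3-dioxolane-2,2′-naphthalen]-6′-yl (2Z)-2-methylbut-2-enoate | C13(OCCO1)CC[C@]2(C)[C@@H](C)[C@H](OC(=O)/C(C)=C\C)CC[C@H]2C3 | intermediate
20 | (4aS,5R,6R,8aS)-4a,5-dimethyl-2-oxodecahydronaphthalen-6-yl (2Z)-2-methylbut-2-enoate | O=C1CC[C@]2(C)[C@@H](C)[C@H](OC(=O)/C(C)=C\C)CC[C@H]2C1 | intermediate
21 | acetone | CC(C)=O | starting material
22 | (3S,4aS,5R,6R,8aS)-3-(2-hydroxypropan-2-yl)-4a,5-dimethyl-2-oxodecahydronaphthalen-6-yl (2Z)-2-methylbut-2-enoate | CC(C)(O)[C@@H]1C[C@]2(C)[C@@H](C)[C@H](OC(=O)/C(C)=C\C)CC[C@H]2CC1=O | intermediate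
23 | (3S,4aS,5R,6R,8aS)-4a,5-dimethyl-2-oxo-3-(prop-1-en-2-yl)decahydronaphthalen-6-yl (2Z)-2-methylbut-2-enoate | C=C(C)[C@@H]1C[C@]2(C)[C@@H](C)[C@H](OC(=O)/C(C)=C\C)CC[C@H]2CC1=O | intermediate
24 | (1S,3S,4aR,5R,6R,8aR)-1-hydroxy-4a,5-dimethyl-2-oxo-3-(prop-1-en-2-yl)decahydronaphthalen-6-yl (2Z)-2-methylbut-2-enoate | C=C(C)[C@@H]1C[C@]2(C)[C@@H](C)[C@H](OC(=O)/C(C)=C\C)CC[C@H]2[C@H](O)C1=O | intermediate
25 | (2E)-3-methylpent-2-enoic acid | CC/C(C)=C/C(=O)O | starting material
26 | (1S,3S,4aR,5R,6R,8aR)-4a,5-dimethyl-1-{[(2E)-3-methylpent-2-enoyl]oxy}-2-oxo-3-(prop-1-en-2-yl)decahydronaphthalen-6-yl (2Z)-2-methylbut-2-enoate | C=C(C)[C@@H]1C[C@]2(C)[C@@H](C)[C@H](OC(=O)/C(C)=C\C)CC[C@H]2[C@H](OC(=O)/C=C(\C)CC)C1=O | target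

**Totals and risks**

Total step count: 13. Longest linear sequence: 13 steps (all other components are purchased).

Steps most likely to fail:

1. Step 6 (proposed new method). The C1 radical may be reduced or undergo intramolecular hydrogen transfer before it adds; the vinylphosphonium salt may oligomerise; or the ylide may be protonated so that olefination stalls. Fallback with known chemistry, from 13 back to 16, by ring-closing metathesis:
   - Wittig methylenation of the acetyl group of 13 (Ph3P=CH2 from Ph3PCH3Br and KOtBu, excess, THF) should give 2-[(7R,8S)-8-methyl-8-(prop-1-en-2-yl)-1,4-dioxaspiro[4.5]decan-7-yl]acetic acid F1.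
   - LiAlH4 reduction should give 2-[(7S,8S)-8-methyl-8-(prop-1-en-2-yl)-1,4-dioxaspiro[4.5]decan-7-yl]ethan-1-ol F2.
   - I2, PPh3 and imidazole should give (7R,8S)-7-(2-iodoethyl)-8-methyl-8-(prop-1-en-2-yl)-1,4-dioxaspiro[4.5]decane F3.
   - CH2=CHMgBr with CuI (cat.) should give (7S,8S)-7-(but-3-en-1-yl)-8-methyl-8-(prop-1-en-2-yl)-1,4-dioxaspiro[4.5]decane F4.
   - Ring-closing metathesis with the second-generation Grubbs catalyst RuCl2(=CHPh)(PCy3)(H2IMes) in CH2Cl2 at 40 °C should close the trisubstituted C3=C4 alkene and return to 16.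

2. Step 11. The elimination may lose regiocontrol and give the conjugated isopropylidene ketone, or the isopropenyl ketone may isomerise into conjugation afterwards. Fallback, from 20 directly to 23 without the aldol adduct: palladium-catalysed α-alkenylation of the ketone enolate with 2-bromopropene (Pd2(dba)3, a dialkylbiarylphosphine, LiN(SiMe3)2, THF, rt), a known enolate–alkenyl halide coupling that installs the isopropenyl group in one bond-forming event; it makes no new intermediate.

3. Step 12. Enolisation may occur at the allylic C7–H instead of C9, leading to oxidation at C7 or to double-bond migration. Fallback, from 22 to 26, with the order of events changed: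
   - Double deprotonation of the aldol 22 (2.2 equiv LiN(iPr)2; the tertiary alkoxide shields the C7 side) and oxidation with the same oxaziridine should give (1S,3S,4aR,5R,6R,8aR)-1-hydroxy-3-(2-hydroxypropan-2-yl)-4a,5-dimethyl-2-oxodecahydronaphthalen-6-yl (2Z)-2-methylbut-2-enoate F5.
   - Selective esterification of the secondary hydroxyl with 25 (DCC, DMAP) should give (1S,3S,4aR,5R,6R,8aR)-3-(2-hydroxypropan-2-yl)-4a,5-dimethyl-1-{[(2E)-3-methylpent-2-enoyl]oxy}-2-oxodecahydronaphthalen-6-yl (2Z)-2-methylbut-2-enoate F6.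
   - Dehydration with SOCl2 and pyridine should then give 26.

Further compounds
F1 | step 6 | 2-[(7R,8S)-8-methyl-8-(prop-1-en-2-yl)-1,4-dioxaspiro[4.5]decan-7-yl]acetic acid | OC(=O)C[C@H]1CC2(CC[C@]1(C)C(C)=C)OCCO2
F2 | step 6 | 2-[(7S,8S)-8-methyl-8-(prop-1-en-2-yl)-1,4-dioxaspiro[4.5]decan-7-yl]ethan-1-ol | OCC[C@H]1CC2(CC[C@]1(C)C(C)=C)OCCO2
F3 | step 6 | (7R,8S)-7-(2-iodoethyl)-8-methyl-8-(prop-1-en-2-yl)-1,4-dioxaspiro[4.5]decane | ICC[C@H]1CC2(CC[C@]1(C)C(C)=C)OCCO2
F4 | step 6 | (7S,8S)-7-(but-3-en-1-yl)-8-methyl-8-(prop-1-en-2-yl)-1,4-dioxaspiro[4.5]decane | C=CCC[C@H]1CC2(CC[C@]1(C)C(C)=C)OCCO2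
F0 | step 11 | none | none
F5 | step 12 | (1S,3S,4aR,5R,6R,8aR)-1-hydroxy-3-(2-hydroxypropan-2-yl)-4a,5-dimethyl-2-oxodecahydronaphthalen-6-yl (2Z)-2-methylbut-2-enoate | CC(C)(O)[C@@H]1C[C@]2(C)[C@@H](C)[C@H](OC(=O)/C(C)=C\C)CC[C@H]2[C@H](O)C1=O
F6 | step 12 | (1S,3S,4aR,5R,6R,8aR)-3-(2-hydroxypropan-2-yl)-4a,5-dimethyl-1-{[(2E)-3-methylpent-2-enoyl]oxy}-2-oxodecahydronaphthalen-6-yl (2Z)-2-methylbut-2-enoate | CC(C)(O)[C@@H]1C[C@]2(C)[C@@H](C)[C@H](OC(=O)/C(C)=C\C)CC[C@H]2[C@H](OC(=O)/C=C(\C)CC)C1=O
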